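**Retrosynthetic overview**
1. The catechol is unmasked last by O-demethylation. The succinamic acid chain comes from hydroxide opening of an N-benzylsuccinimide.
2. The C2 bromine is removed next (electrophilic bromination para to the 5-methoxy group), and the 4-methoxy group is traced back to a free phenol.
3. Key disconnection is the aryl C1–CH2 bond. It is made by a Mannich-type amidoalkylation (Tscherniak–Einhorn) of 2-bromo-6-methoxyphenol with N-(hydroxymethyl)succinimide, para to the OH because both ortho positions are occupied.
4. The two fragments come from succinimide plus formaldehyde, and from guaiacol by ortho-selective bromination.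
5. No ring is formed. The benzene ring and the five-membered imide ring are bought, and the imide ring is opened in step 6.

Assumption: the target SMILES has no stereocentre and no double-bond geometry, so the compound is achiral and no stereocontrol is needed.

**Step 1**
Reactants: 1 succinimide; 2 formaldehyde (37% aqueous)
Product: 3 N-(hydroxymethyl)succinimide
Conditions: 2 (1.1 equiv), K2CO3 (1 mol %), H2O, 80 °C, 1 h; evaporate, recrystallise from EtOAc
Reagents that add atoms: none
Why: In this base-catalysed N-hydroxymethylation the acidic imide N–H adds to formaldehyde and gives the crystalline hemiaminal, a storable iminium precursor for the Mannich-type step; no stereocentre is formed.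

**Step 2**
Reactants: 4 guaiacol (2-methoxyphenol)
Product: 5 2-bromo-6-methoxyphenol
Conditions: tBuNH2 (2.0 equiv), Br2 (1.0 equiv), toluene, −30 °C; then 4 in CH2Cl2, −78 °C → rt
Reagents that add atoms: bromine, BrBr
Why: In this Pearson-type ortho-bromination the N-bromoamine made in the flask delivers bromine within a hydrogen-bonded phenol complex at low temperature, so electrophilic substitution goes to the free ortho carbon and not to the para carbon.

**Step 3**
Reactants: 3 N-(hydroxymethyl)succinimide; 5 2-bromo-6-methoxyphenol
Product: 7 N-(3-bromo-4-hydroxy-5-methoxybenzyl)succinimide, via N-methylidenesuccinimidium ion 6 (not isolated)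
Conditions: conc. H2SO4/AcOH (1:4), 0 °C → rt, 16 h (5 in 1.05 equiv); pour on ice, filter, recrystallise from EtOH
Reagents that add atoms: none
Why: In this Tscherniak–Einhorn amidoalkylation (aromatic Mannich-type reaction) acid ionises 3 to the N-acyliminium ion 6, which the phenol attacks at the only free OH-activated position (para, since Br and OMe block both ortho carbons), forming the aryl–CH2 bond without creating a stereocentre.

**Step 4**
Reactants: 7 N-(3-bromo-4-hydroxy-5-methoxybenzyl)succinimide
Product: 8 N-(3-bromo-4,5-dimethoxybenzyl)succinimide
Conditions: MeI (1.5 equiv), K2CO3 (1.5 equiv), dry DMF, rt, 12 h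
Reagents that add atoms: iodomethane, CI
Why: This Williamson ether synthesis on the phenolate (as in 5-bromovanillin to 5-bromoveratraldehyde) leaves the imide untouched under dry carbonate conditions and removes the para-phenolate that could later expel the imide or suffer ipso attack.

**Step 5**
Reactants: 8 N-(3-bromo-4,5-dimethoxybenzyl)succinimide
Product: 9 N-(2,3-dibromo-4,5-dimethoxybenzyl)succinimide
Conditions: Br2 (1.1 equiv), AcOH, dark, rt → 40 °C, 6 h; aq. NaHSO3 quench, recrystallise
Reagents that add atoms: bromine, BrBr
Why: In this electrophilic aromatic bromination the 5-methoxy group is the dominant donor and directs para to C2 (the outcome seen for 5-bromovanillin to 5,6-dibromovanillin), while its in-plane methyl group shields C6.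

**Step 6**
Reactants: 9 N-(2,3-dibromo-4,5-dimethoxybenzyl)succinimide
Product: 11 4-[(2,3-dibromo-4,5-dimethoxybenzyl)amino]-4-oxobutanoic acid, via lithium succinamate salt 10 (not isolated)
Conditions: LiOH·H2O (2.0 equiv), THF/H2O (3:1), 0 °C → rt, 1 h; then 1 M HCl to pH 2, filter or extract with EtOAc
Reagents that add atoms: lithium hydroxide, [Li+].[OH-]
Why: In this imide hydrolysis (nucleophilic acyl substitution) hydroxide opens the activated, symmetrical imide within minutes at either carbonyl to the same product, and the resulting carboxylate amide resists further hydrolysis.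

**Step 7**
Reactants: 11 4-[(2,3-dibromo-4,5-dimethoxybenzyl)amino]-4-oxobutanoic acid
Product: 12 4-[(2,3-dibromo-4,5-dihydroxybenzyl)amino]-4-oxobutanoic acid (target)
Conditions: BBr3 (1 M in CH2Cl2, 6 equiv), CH2Cl2, −78 °C → rt, 12 h; ice-water quench (no MeOH), EtOAc extraction
Reagents that add atoms: none
Why: In this Lewis-acid aryl methyl ether cleavage BBr3 binds the ether oxygens and bromide removes both methyl groups by SN2, while aryl bromides, amide and acid survive and the water quench avoids methyl ester formation.

**Compound list**
1 | succinimide | O=C1CCC(=O)N1 | starting material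
2 | formaldehyde | C=O | starting material
3 | N-(hydroxymethyl)succinimide | O=C1CCC(=O)N1CO | intermediate
4 | guaiacol (2-methoxyphenol) | COc1ccccc1O | starting material
5 | 2-bromo-6-methoxyphenol | COc1cccc(Br)c1O | intermediate
6 | N-methylidenesuccinimidium ion (N-acyliminium, not isolated) | C=[N+]1C(=O)CCC1=O | intermediate
7 | N-(3-bromo-4-hydroxy-5-methoxybenzyl)succinimide | COc1cc(CN2C(=O)CCC2=O)cc(Br)c1O | intermediate
8 | N-(3-bromo-4,5-dimethoxybenzyl)succinimide | COc1cc(CN2C(=O)CCC2=O)cc(Br)c1OC | intermediate
9 | N-(2,3-dibromo-4,5-dimethoxybenzyl)succinimide | COc1cc(CN2C(=O)CCC2=O)c(Br)c(Br)c1OC | intermediate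
10 | lithium 4-[(2,3-dibromo-4,5-dimethoxybenzyl)amino]-4-oxobutanoate (not isolated) | [Li+].[O-]C(=O)CCC(=O)NCc1cc(OC)c(OC)c(Br)c1Br | intermediate
11 | 4-[(2,3-dibromo-4,5-dimethoxybenzyl)amino]-4-oxobutanoic acid | O=C(O)CCC(=O)NCc1cc(OC)c(OC)c(Br)c1Br | intermediate
12 | 4-[(2,3-dibromo-4,5-dihydroxybenzyl)amino]-4-oxobutanoic acid | O=C(O)CCC(=O)NCc1cc(O)c(O)c(Br)c1Br | target

**Step count**
- Total step count: 7.
- Longest linear sequence: 6 (steps 2, 3, 4, 5, 6, 7 from guaiacol, or equally steps 1, 3, 4, 5, 6, 7 from succinimide).

**Three steps most likely to fail**

**Step 3** (low conversion of the imide-derived iminium ion, or diarylmethane formation in strong acid). The fallback sets out from 5 and comes back at 7.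
- A classical three-component phenol Mannich reaction of 5 with 2 and aqueous dimethylamine in refluxing EtOH gives 2-bromo-4-[(dimethylamino)methyl]-6-methoxyphenol F1. Attack is again para because both ortho positions are blocked.
- Heating this Mannich base with 1 in DMF at 130 °C under a nitrogen sweep expels the amine and forms 2-bromo-6-methoxy-4-methylidenecyclohexa-2,5-dien-1-one F2, a para-quinone methide that is not isolated.
- The imide nitrogen of 1 adds to the exocyclic carbon of the quinone methide and delivers 7.

**Step 5** (C2/C6 isomer mixture or over-bromination of the dimethyl ether). The fallback sets out from 7 and comes back at 9.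
- The free phenol is brominated first (Br2, AcOH, rt), the direct counterpart of the 5-bromovanillin to 5,6-dibromovanillin conversion. This gives N-(2,3-dibromo-4-hydroxy-5-methoxybenzyl)succinimide F3.
- As an acidic phenol it can be freed of isomers by crystallisation.
- O-methylation with MeI and K2CO3 in DMF then gives 9.

**Step 7** (poor solubility of the amic acid in CH2Cl2, or partial re-closure to the imide under BBr3). The fallback sets out from 9 and comes back at 12.
- The neutral, CH2Cl2-soluble imide is demethylated first (BBr3, CH2Cl2, −78 °C → rt). This gives N-(2,3-dibromo-4,5-dihydroxybenzyl)succinimide F4.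
- The imide ring is then opened with degassed 1 M NaOH (4 equiv) at 0 °C under argon for about 10 min. The short time keeps catechol oxidation and quinone methide loss of the imide from competing.
- Immediate acidification with HCl gives 12.

**Further compounds**
F1 | step 3 | 2-bromo-4-[(dimethylamino)methyl]-6-methoxyphenol | COc1cc(CN(C)C)cc(Br)c1O
F2 | step 3 | 2-bromo-6-methoxy-4-methylidenecyclohexa-2,5-dien-1-one | COC1=CC(=C)C=C(Br)C1=O
F3 | step 5 | N-(2,3-dibromo-4-hydroxy-5-methoxybenzyl)succinimide | COc1cc(CN2C(=O)CCC2=O)c(Br)c(Br)c1O
F4 | step 7 | N-(2,3-dibromo-4,5-dihydroxybenzyl)succinimide | O=C1CCC(=O)N1Cc1cc(O)c(O)c(Br)c1Br
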